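the same everywhere: G 2.9 M
- north-west: Z 1.4 mM; run made earlier
- south: Z 5.8 mM; run made earlier
- delta: Z 2.9 mM; time 15 h
- epsilon: Z 2.9 mM; time 12 h

| run | time / h | J / % | X / % | Q / % | G / % |
|---|---|---|---|---|---|
| north-west | 0.833 | 1 | 0 | 1 | 96 |
| north-west | 2.50 | 0 | 4 | 6 | 85 |
| north-west | 4.00 | 3 | 3 | 9 | 83 |
| north-west | 6.00 | 0 | 1 | 11 | 75 |
| north-west | 10.0 | 0 | 4 | 24 | 57 |
| south | 0.833 | 0 | 5 | 2 | 92 |
| south | 1.33 | 0 | 3 | 5 | 82 |
| south | 2.50 | 0 | 7 | 13 | 72 |
| south | 5.00 | 0 | 9 | 39 | 50 |
| south | 10.0 | 0 | 9 | 64 | 21 |

(standard deviation of a reading: 2 percentage points)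

* which of these there is most of at the end, counted by the G in it, delta (G / X / J / Q)
* which of these there is most of at the end, counted by the G in it, epsilon (G / X / J / Q)
* the largest of these amounts at the end, in percent of the G charged, delta
* the largest of these amounts at the end, in percent of the G charged, epsilon

- a species is counted by the G in it: one Q counts as two
- the numbers in the tables scatter by 2 percentage points (one standard deviation)

The easy step comes first: in the last reading of the south run X stands at 9 %, small beside Q at 64 %, and J reads 0 %. So we watch two rates, the one making Q and the one losing G, and divide the first by the second.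

Last readings give Q over G lost as 0.558 in the north-west run and 0.810 in the south run, so it is higher at the higher [Z]. Delta and epsilon both have [Z] = 2.9 mM, close to the geometric middle of those runs, so we take the geometric mean, 0.672. This is the yield ratio s, Q over G lost at the last reading, an overall selectivity. Time does not drop out of it: the south run reads 0.250 at 0.833 h and climbs to 0.810 at 10.0 h, so we carry s to the later ends of delta and epsilon as an estimate that may stand low.

Time enters our reckoning through G lost. The same middle of the two first-order constants gives 0.0937 h⁻¹, which leaves G at 24.5 % in delta and 32.5 % in epsilon. Our reckoning therefore puts Q first, at 50.7 % in delta and 45.4 % in epsilon.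

The forecast, noting that “the balance runs a few percent short”, also named Q for delta and Q for epsilon, but higher than ours, at 61 % and 54 %.

    2 G → L (k = 0.00360 M⁻¹ h⁻¹)
    G + X → Q (k = 0.240 M⁻¹ h⁻¹)
    J → Z + X (k = 220 h⁻¹)
    G + Z ⇌ J (K = 0.640 M⁻¹, k = 17.0 M⁻¹ h⁻¹)

Delta gives Q at 55.1 %, and epsilon gives Q at 47.5 %. At the end of delta, L holds 11.6 % of the G charged. Delta's own yield ratio comes to 0.759, higher than our s of 0.672. Applied to the G that epsilon lost, with 36 % left, our s gives 43.0 % of Q, and the epsilon flask holds 47.5 %.

(The earlier runs and the new flask come from a simulation for an exercise, and the scatter is random.)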